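The runs come from a simulation with made-up constants; the scatter is artificial.

Stopping the flask is the decision to prepare, and the ring to be had at the stop depends on how the starting material divides between ring closure and its bimolecular losses.

| flask | starting material | remark | time |
|---|---|---|---|
| grey | 1 M | run made earlier |  |
| flask | 2.0 M |  | 2.5 d |
grey run (percent of the starting material charged)

| time / h | ring / % | starting material / % |
|---|---|---|
| 1.33 | 6.6 | 87.8 |
| 2.50 | 12.7 | 79.4 |
| 4.00 | 17.7 | 69.0 |
| 6.00 | 24.5 | 58.4 |
| 10.0 | 34.3 | 42.7 |
| 20.0 | 48.8 | 21.1 |

(standard deviation of a reading: 0.3 percentage points)
- time, not beyond 2.5 d, at which the flask holds most ring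
- the amount of ring, in percent of the starting material charged, at that time
- the analysis behind the earlier runs scatters by 0.3 percentage points, standard deviation

Take ring closure first, as the one step. The reckoning then sends 100 percent of the charge to ring, and the grey run at 6.00 h, with ring over mean c(starting material), gives 0.0516 /h, a half-life of 0.560 d.

Now add loss second order in starting material. At that reading, ring against the starting material consumed otherwise, times mean c(starting material), gives 1.13 M for the crossover concentration: the c(starting material) at which ring and bimolecular loss take equal shares, an effective molarity. Ring's share at any c is crossover/(crossover + c). Summed from charge c0 to zero, it gives (crossover/c0) ln(1 + c0/crossover), here 57.7%.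

Then add ring loss. The same sum for the grey run at 20.0 h gives 52.4% against 48.8% read. Taken as first-order loss from half the final ring, the gap gives 0.00729 /h, a half-life of 3.96 d. As a rough reckoning of this text, ageing the ring for 3 closure half-lives, 1.68 d, leaves 43.0% near that time.

The forecast says 44.5% at 1.5 d, reasoning that “a second-order loss runs alongside ring closure”; its time is earlier than this reckoning's and its ring higher.

The flask gives 43.2% at 1.42 d. Ring stays within 5.00% of that from 0.903 d to 2.17 d and stands at 39.5% at 2.50 d.

    starting material → ring (k = 0.0550 /h)
    2 starting material → open dimer (k = 0.0220 /M/h)
    starting material + open dimer → open trimer (k = 0.0260 /M/h)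
    ring → over-reaction product (k = 0.00690 /h)

This flask is charged at 2.0 M, above the crossover, so ring's reckoned opening share is 36.1%. The run without the step to open dimer peaks at 74.2% instead of 43.2%, the largest single effect here, 31 percentage points against 12 points for ring loss. The forecast would fail if ring proved stable: that run peaks at 54.8%.

At 0.80 M, below the crossover, the sum gives 75.7%, and the same ageing 56.4%. That neighbour's computed best is 57.3%.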